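(The numbers in the tables were generated by integration from invented constants; scatter was added.)

The trap in grey was to read the split of the capture off the charges, since a nucleophile does not stay at its charge: by the last zeta reading the second nucleophile had given up 25.9% of its own charge and the first nucleophile 8.19%.

| flask | substrate | first nucleophile | second nucleophile | remark | time |
|---|---|---|---|---|---|
| zeta | 46 mM | 340 mM | 50.6 mM | run made earlier |  |
| grey | 46 mM | 230 mM | 51.0 mM |  | 25 min |
| ochre | 46 mM | 230 mM | 66.0 mM |  | 25 min |
| red | 46 mM | 230 mM | 86.0 mM |  | 25 min |

zeta run (percent of the substrate charged)

| time / min | isomer of the product / % | other capture product / % | solvolysis product / % | substrate / % | target / % |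
|---|---|---|---|---|---|
| 1.33 | 1.3 | 14.0 | 1.9 | 52.8 | 26.0 |
| 2.50 | 5.8 | 20.9 | 1.7 | 31.7 | 37.6 |
| 4.00 | 10.4 | 25.9 | 3.8 | 15.3 | 43.7 |
| 5.00 | 14.8 | 28.5 | 4.0 | 9.9 | 45.7 |

(standard deviation of a reading: 0.5 percentage points)



1. which of these there is most of at the end, counted by the substrate in it, grey (target / solvolysis product / isomer of the product / other capture product)
2. which of these there is most of at the end, counted by the substrate in it, ochre (target / solvolysis product / isomer of the product / other capture product)
3. which of these there is most of at the end, counted by the substrate in it, red (target / solvolysis product / isomer of the product / other capture product)
4. how much there is at the end of the one of these that leads, in percent of the substrate charged: grey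
5. how much there is at the end of the one of these that leads, in percent of the substrate charged: ochre
6. how much there is at the end of the one of these that leads, in percent of the substrate charged: red

In zeta, target plus isomer over other capture product rose from 1.95 to 2.12 as the second nucleophile fell. I therefore froze a short-lived intermediate, passing on what the substrate gave it, and carried one selectivity factor, the capture ratio: the logarithm of the fraction of first nucleophile left, over the same for the second. At the last zeta reading it was 0.285, and at the first 0.276.

I took grey in slow motion. In the first instants the substrate left at the zeta reading of 0.456 min⁻¹, and at charge levels other capture product took 43.8% of the capture. Solvolysis took 4.30% in zeta, leaving 95.7% for capture. In the middle I used levels midway between start and finish: 81.1% of the second nucleophile's charge and 94.6% of the first's. By the end, 0.00112% of the substrate remained by my reckoning. Other capture product came to 38.3% in grey. The same reckoning gave 44.8% in ochre and 51.6% in red.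

In red, target plus isomer came to 44.1%, less than other capture product, so I put that product first there. To lead in grey, the isomer needed 66.7% of the pair, against 24.5% at the last zeta reading. In that run the isomer stood higher at the last reading, 14.8%, than at the one before, 10.4%, so the readings did not show where it stopped, and my own reckoning named no leader for grey; here the forecast differs from it, for it did name one.

The forecast named isomer of the product for grey at 48%, other capture product for ochre at 44.3%, and other capture product for red at 51.7%, adding “Ochre is close, but other capture is favoured.”

The flasks gave other capture product in grey at 38.5%, other capture product in ochre at 45.2%, and other capture product in red at 52.2%.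

    substrate → intermediate (k = 0.467 min⁻¹)
    first nucleophile + intermediate → target (k = 20.4 M⁻¹ min⁻¹)
    second nucleophile + intermediate → other capture product (k = 72.8 M⁻¹ min⁻¹)
    intermediate → solvolysis product (k = 0.397 min⁻¹)
    target ⇌ isomer of the product (K = 0.850, k = 0.104 min⁻¹)

Grey's other capture product stood at 38.5% against my 38.3%, and the isomer held 45.6% of the pair, below the 66.7% it required. The forecast's 48% parted from the flask there. I took the neighbour of ochre with 26 mM of second nucleophile and applied the same factor: other capture product reckoned 23.4% and stood at 23.5%. Grey's split of the pair put target at 39.3%, and target led that flask at 38.1%.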